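Ring C, the 3',5'-dimethoxycyclohexadienone, is traced back to dimethyl squarate. C3', C4', C5' and C6' are the four squarate carbons with their oxygens. C2' and spiro carbon C5 are the two carbons of a terminal alkyne. The key-step precursor is an open chain: a 4-alkynyl-2,3,4-trimethoxycyclobutenone tied through the C6–C9 stereotriad to a bromotrimethoxybenzene (ring A). In one flask a 7-exo-dig reductive Heck closure makes ring B. Then 4π opening and 6π closure (Moore rearrangement) enlarge the four-membered ring to ring C and create the quaternary spiro carbon. The final mirror symmetry of ring C through C5 and C4' makes alkene geometry and spiro configuration irrelevant. A reduction/hydrolysis carbonyl shift ends the route.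

Key step: step 8

Remark: 1, 2 and 12 are taken as commercial; the alkynyl- or alkenyl-bearing cyclobutenone carbon of 14–16 and the spiro and carbinol carbons of ring C in 18 and 19 form as epimer mixtures that converge in steps 8 and 9, so they are drawn without configuration.

Step 1
Reactants: 1 2-bromo-3,4,5-trimethoxybenzaldehyde; 2 (Z)-crotylboronic acid pinacol ester
Product: 4 (1R,2S)-1-(2-bromo-3,4,5-trimethoxyphenyl)-2-methylbut-3-en-1-ol, via pinacol borate 3 (not isolated)
Conditions: (R)-3,3'-bis(2,4,6-triisopropylphenyl)-1,1'-binaphthyl-2,2'-diyl hydrogen phosphate (5 mol %), 4 Å molecular sieves, toluene, −30 °C; aq NaHCO3 work-up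
Reagents that add atoms: none
Why: Chiral-phosphoric-acid-catalysed crotylboration through a closed chair transition state, in which the (Z)-geometry of 2 sets the syn C1/C2 relationship and the (R)-configured catalyst should direct attack to the Re face of 1, giving (1R,2S).

Step 2
Reactants: 4 (1R,2S)-1-(2-bromo-3,4,5-trimethoxyphenyl)-2-methylbut-3-en-1-ol
Product: 5 (1R,2S)-1-(2-bromo-3,4,5-trimethoxyphenyl)-2-methylbut-3-en-1-yl acrylate
Conditions: acryloyl chloride, Et3N, DMAP (cat.), CH2Cl2, 0 °C
Reagents that add atoms: acryloyl chloride, C=CC(=O)Cl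
Why: DMAP-assisted O-acylation of a secondary alcohol, which touches no stereocentre.

Step 3
Reactants: 5 (1R,2S)-1-(2-bromo-3,4,5-trimethoxyphenyl)-2-methylbut-3-en-1-yl acrylate
Product: 6 (5S,6R)-6-(2-bromo-3,4,5-trimethoxyphenyl)-5-methyl-5,6-dihydro-2H-pyran-2-one
Conditions: second-generation Grubbs catalyst (5 mol %), CH2Cl2, 40 °C, dilute
Reagents that add atoms: none
Why: Ring-closing metathesis of the acrylate with the terminal alkene, driven by loss of ethylene, should close the unsaturated six-membered lactone without touching C5 and C6.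

Step 4
Reactants: 6 (5S,6R)-6-(2-bromo-3,4,5-trimethoxyphenyl)-5-methyl-5,6-dihydro-2H-pyran-2-one
Product: 8 (4R,5S,6R)-6-(2-bromo-3,4,5-trimethoxyphenyl)-4,5-dimethyltetrahydro-2H-pyran-2-one, via lithium enolate 7 (not isolated)
Conditions: Me2CuLi (from MeLi and CuI), Et2O, −78 °C; aq NH4Cl
Reagents that add atoms: lithium dimethylcuprate, [Li+].C[Cu-]C
Why: Gilman cuprate 1,4-addition, in which the half-chair with pseudo-equatorial aryl and pseudo-axial C5 methyl is attacked axially at C4 anti to that methyl, setting the 4,5-trans relationship (4R), while the aryl bromide should stay intact at −78 °C.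

Step 5
Reactants: 8 (4R,5S,6R)-6-(2-bromo-3,4,5-trimethoxyphenyl)-4,5-dimethyltetrahydro-2H-pyran-2-one
Product: 10 (1R,2S,3R)-1-(2-bromo-3,4,5-trimethoxyphenyl)-2,3-dimethylhex-5-yn-1-ol, via lactol 9 (not isolated)
Conditions: iBu2AlH, CH2Cl2, −78 °C; then MeOH, K2CO3, dimethyl (1-diazo-2-oxopropyl)phosphonate, −78 °C to rt
Reagents that add atoms: dimethyl (1-diazo-2-oxopropyl)phosphonate, COP(=O)(OC)C(=[N+]=[N-])C(C)=O
Why: Partial reduction of the lactone and Ohira–Bestmann homologation of the open hydroxy aldehyde form of the lactol in the same flask turn the lactone carbonyl carbon into the internal alkyne carbon, and the adjacent carbon is a CH2, so no stereocentre can epimerise.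

Step 6
Reactants: 10 (1R,2S,3R)-1-(2-bromo-3,4,5-trimethoxyphenyl)-2,3-dimethylhex-5-yn-1-ol
Product: 11 (1R,2S,3R)-1-(2-bromo-3,4,5-trimethoxyphenyl)-2,3-dimethylhex-5-yn-1-yl benzoate
Conditions: BzCl, Et3N, DMAP, CH2Cl2, 0 °C to rt
Reagents that add atoms: benzoyl chloride, O=C(Cl)c1ccccc1
Why: DMAP-catalysed benzoylation with retention at C1 installs the ester of the target early and thereby saves a protecting group.

Step 7
Reactants: 11 (1R,2S,3R)-1-(2-bromo-3,4,5-trimethoxyphenyl)-2,3-dimethylhex-5-yn-1-yl benzoate; 12 dimethyl squarate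
Product: 15 (1R,2S,3R)-1-(2-bromo-3,4,5-trimethoxyphenyl)-2,3-dimethyl-6-(1,2,3-trimethoxy-4-oxocyclobut-2-en-1-yl)hex-5-yn-1-yl benzoate, via lithium acetylide 13 (not isolated), via lithium alkoxide 14 (not isolated)
Conditions: LiN(iPr)2, THF, −78 °C; 12, −78 °C; then MeOTf, −78 to 0 °C
Reagents that add atoms: methyl trifluoromethanesulfonate, COS(=O)(=O)C(F)(F)F
Why: 1,2-Addition of a lithium acetylide to one carbonyl of the squarate ester and O-methylation of the alkoxide in situ is the standard entry to Moore substrates, the amide base should remove only the alkyne proton at −78 °C where benzoate and aryl bromide survive, and the new quaternary carbon forms without control because step 8 erases it.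

Step 8
Reactants: 15 (1R,2S,3R)-1-(2-bromo-3,4,5-trimethoxyphenyl)-2,3-dimethyl-6-(1,2,3-trimethoxy-4-oxocyclobut-2-en-1-yl)hex-5-yn-1-yl benzoate
Product: 18 (7R,8S,9R)-2,3,3',4,4',5'-hexamethoxy-7,8-dimethyl-6'-oxo-6,7,8,9-tetrahydrospiro[benzo[7]annulene-5,1'-cyclohexa[2,4]dien]-9-yl benzoate, via alkenylcyclobutenone 16 (not isolated), via dienylketene 17 (not isolated)
Conditions: Pd(OAc)2 (10 mol %), P(t-Bu)3·HBF4 (20 mol %), HCO2Na (1.5 equiv), dry degassed DMF, 60 °C until 15 is consumed; then dilution with toluene, 110 °C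
Reagents that add atoms: none
Why: Zerovalent palladium should insert into the C–Br bond of ring A, the arylpalladium adds syn across the tethered alkyne and formate delivers hydride to the vinylpalladium, which gives 16 with the cyclobutenone cis to C6; at 110 °C the C1–C4 bond of the cyclobutenone opens by conrotatory 4π electrocyclic cleavage to dienylketene 17, whose ketene carbon bonds to the alkylidene carbon C5 in a disrotatory 6π electrocyclization. The closest known reaction types are the intramolecular reductive Heck cyclization of aryl halides onto internal alkynes and the Moore rearrangement of 4-alkenylcyclobutenones, in the variant that stops at a 6,6-disubstituted cyclohexa-2,4-dienone because the terminus carries no hydrogen. Ring B closes in the 7-exo-dig mode (the 8-endo mode is barred by the geometry of syn insertion), and ring C forms by 6π closure, so that the four squarate carbons and the two former alkyne carbons make up the six-membered ring. The only new stereocentre is spiro carbon C5, which needs no control because step 9 makes ring C mirror-symmetric, while the cyclobutenone stereocentre is erased on ring opening and C7, C8 and C9 are spectators. The step needs inward rotation of the alkenyl group, secured by the strong outward preference of the methoxy donor on the same carbon and by the reversibility of a wrong-way opening, and it needs carbopalladation to outrun hydrodebromination and thermal opening of 15, secured by the bulky electron-rich phosphine that allows 60 °C and by a small excess of poorly soluble formate. Aromatisation of 18 is blocked by the quaternary carbon, and dilution suppresses bimolecular ketene reactions.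

Step 9
Reactants: 18 (7R,8S,9R)-2,3,3',4,4',5'-hexamethoxy-7,8-dimethyl-6'-oxo-6,7,8,9-tetrahydrospiro[benzo[7]annulene-5,1'-cyclohexa[2,4]dien]-9-yl benzoate
Product: 20 (7R,8S,9R)-2,3,3',4,5'-pentamethoxy-7,8-dimethyl-4'-oxo-6,7,8,9-tetrahydrospiro[benzo[7]annulene-5,1'-cyclohexa[2,5]dien]-9-yl benzoate, via dienol 19 (not isolated)
Conditions: NaBH4, CeCl3·7H2O, MeOH, −20 to 0 °C; then 0.5 M aq HCl, THF, 0 °C
Reagents that add atoms: water, O
Why: Luche 1,2-reduction of the vinylogous ester carbonyl C6'=O spares the benzoate, and acid ionisation of the allylic alcohol to the methoxy-stabilised cyclohexadienyl cation followed by hydrolysis at C4' (Stork–Danheiser-type carbonyl transposition) should give the cross-conjugated dienone, whereby the carbinol and spiro stereocentres vanish.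

Compound list
1 | 2-bromo-3,4,5-trimethoxybenzaldehyde | O=Cc1cc(OC)c(OC)c(OC)c1Br | starting material
2 | (Z)-crotylboronic acid pinacol ester | C/C=C\CB1OC(C)(C)C(C)(C)O1 | starting material
3 | pinacol borate of alcohol 4 (O–B ester, same configuration) | C=C[C@H](C)[C@@H](OB1OC(C)(C)C(C)(C)O1)c2cc(OC)c(OC)c(OC)c2Br | intermediate
4 | (1R,2S)-1-(2-bromo-3,4,5-trimethoxyphenyl)-2-methylbut-3-en-1-ol (syn) | C=C[C@H](C)[C@@H](O)c1cc(OC)c(OC)c(OC)c1Br | intermediate
5 | acrylate of 4 | C=C[C@H](C)[C@@H](OC(=O)C=C)c1cc(OC)c(OC)c(OC)c1Br | intermediate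
6 | (5S,6R)-6-(2-bromo-3,4,5-trimethoxyphenyl)-5-methyl-5,6-dihydro-2H-pyran-2-one (5,6-cis) | O=C1C=C[C@H](C)[C@@H](O1)c2cc(OC)c(OC)c(OC)c2Br | intermediate
7 | lithium enolate of lactone 8 (same configuration at the three stereocentres) | [Li]OC1=C[C@@H](C)[C@H](C)[C@@H](O1)c2cc(OC)c(OC)c(OC)c2Br | intermediate
8 | (4R,5S,6R)-6-(2-bromo-3,4,5-trimethoxyphenyl)-4,5-dimethyltetrahydro-2H-pyran-2-one (4,5-trans, 5,6-cis) | O=C1C[C@@H](C)[C@H](C)[C@@H](O1)c2cc(OC)c(OC)c(OC)c2Br | intermediate
9 | lactol of 8 (anomer mixture) | OC1C[C@@H](C)[C@H](C)[C@@H](O1)c2cc(OC)c(OC)c(OC)c2Br | intermediate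
10 | (1R,2S,3R)-1-(2-bromo-3,4,5-trimethoxyphenyl)-2,3-dimethylhex-5-yn-1-ol | C#CC[C@@H](C)[C@H](C)[C@@H](O)c1cc(OC)c(OC)c(OC)c1Br | intermediate
11 | benzoate of 10 | C#CC[C@@H](C)[C@H](C)[C@@H](OC(=O)c1ccccc1)c1cc(OC)c(OC)c(OC)c1Br | intermediate
12 | dimethyl squarate (3,4-dimethoxycyclobut-3-ene-1,2-dione) | COC1=C(OC)C(=O)C1=O | starting material
13 | lithium acetylide of 11 | [Li]C#CC[C@@H](C)[C@H](C)[C@@H](OC(=O)c1ccccc1)c1cc(OC)c(OC)c(OC)c1Br | intermediate
14 | lithium alkoxide from 1,2-addition of 13 to 12 | COC1=C(OC)C(O[Li])(C#CC[C@@H](C)[C@H](C)[C@@H](OC(=O)c2ccccc2)c2cc(OC)c(OC)c(OC)c2Br)C1=O | intermediate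
15 | 4-alkynyl-2,3,4-trimethoxycyclobut-2-enone carrying the (1R,2S,3R)-benzoate chain and the bromoarene | COC1=C(OC)C(OC)(C#CC[C@@H](C)[C@H](C)[C@@H](OC(=O)c2ccccc2)c2cc(OC)c(OC)c(OC)c2Br)C1=O | intermediate
16 | (7R,8S,9R,E)-2,3,4-trimethoxy-7,8-dimethyl-5-[(1,2,3-trimethoxy-4-oxocyclobut-2-en-1-yl)methylidene]-6,7,8,9-tetrahydro-5H-benzo[7]annulen-9-yl benzoate | COC1=C(OC)C(OC)(/C=C2\C[C@@H](C)[C@H](C)[C@@H](OC(=O)c3ccccc3)c3cc(OC)c(OC)c(OC)c23)C1=O | intermediate
17 | dienylketene from ring opening of 16 (alkenyl group inward) | O=C=C(OC)/C(OC)=C(OC)\C=C1/C[C@@H](C)[C@H](C)[C@@H](OC(=O)c2ccccc2)c2cc(OC)c(OC)c(OC)c12 | intermediate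
18 | spiro cyclohexa-2,4-dienone: (7R,8S,9R)-2,3,3',4,4',5'-hexamethoxy-7,8-dimethyl-6'-oxo-6,7,8,9-tetrahydrospiro[benzo[7]annulene-5,1'-cyclohexa[2,4]dien]-9-yl benzoate | COC1=CC2(C[C@@H](C)[C@H](C)[C@@H](OC(=O)c3ccccc3)c3cc(OC)c(OC)c(OC)c23)C(=O)C(OC)=C1OC | intermediate
19 | 6'-hydroxy dienol from 1,2-reduction of 18 | COC1=CC2(C[C@@H](C)[C@H](C)[C@@H](OC(=O)c3ccccc3)c3cc(OC)c(OC)c(OC)c23)C(O)C(OC)=C1OC | intermediate
20 | CNP0201356.1, (7R,8S,9R)-2,3,3',4,5'-pentamethoxy-7,8-dimethyl-4'-oxo-6,7,8,9-tetrahydrospiro[benzo[7]annulene-5,1'-cyclohexa[2,5]dien]-9-yl benzoate | COC1=CC2(C=C(OC)C1=O)C[C@@H](C)[C@H](C)[C@@H](OC(=O)c1ccccc1)c1cc(OC)c(OC)c(OC)c12 | target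

Total step count: 9. Longest linear sequence: 9 steps (1 to 20).

Steps most likely to fail

1. Step 8. Hydride transfer to the arylpalladium may come before the slow closure of the seven-membered ring. The alkynylcyclobutenone may also open thermally before it has cyclised. The fallback sets out from 11 and closes ring B before the fragile cyclobutenone is attached.
   - LiN(iPr)2 (via 13) and then Me3SiCl should give the silylalkyne F1.
   - The same reductive Heck cyclization, now free to run at 100 °C, should give the (E)-vinylsilane F2.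
   - Iododesilylation with N-iodosuccinimide in (CF3)2CHOH should give, with retention, the (E)-vinyl iodide F3.
   - Iodine–magnesium exchange with iPrMgCl·LiCl at −20 °C, which tolerates the benzoate, should give the alkenylmagnesium chloride F4.
   - Addition of F4 to 12 should give the tertiary alcohol F5.
   - MeI/Ag2O then gives 16, where the fallback rejoins the route. Here 16 is isolated and heated alone in dilute toluene at 110 °C to reach 18.

2. Step 9. Hydride delivery to the carbonyl next to the spiro carbon may be sluggish under conditions mild enough for the benzoate. The fallback sets out from 18 and gives up the ester for a time.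
   - Excess iBu2AlH in CH2Cl2 at −78 °C should reduce both the ketone and the benzoate to the diol F6.
   - Dilute HCl in THF at 0 °C should transpose it to the hydroxy dienone F7.
   - BzCl, Et3N and DMAP then give 20.

3. Step 7. The acetylide or the amide base may attack the benzoate, and O-methylation may stay incomplete. The fallback sets out from 10 and changes the protecting-group plan.
   - Et3SiCl/imidazole should give the silyl ether F8.
   - LiN(iPr)2 should give its lithium acetylide F9.
   - Addition to 12 should give the lithium alkoxide F10.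
   - MeOTf should give the silyl-protected alkynylcyclobutenone F11.
   - HF·pyridine should free the alcohol F12.
   - BzCl/DMAP leads back to 15.

Further compounds
F1 | step 8 | (1R,2S,3R)-1-(2-bromo-3,4,5-trimethoxyphenyl)-2,3-dimethyl-6-(trimethylsilyl)hex-5-yn-1-yl benzoate | C[Si](C)(C)C#CC[C@@H](C)[C@H](C)[C@@H](OC(=O)c1ccccc1)c1cc(OC)c(OC)c(OC)c1Br
F2 | step 8 | (7R,8S,9R,E)-2,3,4-trimethoxy-7,8-dimethyl-5-[(trimethylsilyl)methylidene]-6,7,8,9-tetrahydro-5H-benzo[7]annulen-9-yl benzoate | C[Si](C)(C)/C=C1\C[C@@H](C)[C@H](C)[C@@H](OC(=O)c2ccccc2)c2cc(OC)c(OC)c(OC)c12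
F3 | step 8 | (7R,8S,9R,E)-5-(iodomethylidene)-2,3,4-trimethoxy-7,8-dimethyl-6,7,8,9-tetrahydro-5H-benzo[7]annulen-9-yl benzoate | I/C=C1\C[C@@H](C)[C@H](C)[C@@H](OC(=O)c2ccccc2)c2cc(OC)c(OC)c(OC)c12
F4 | step 8 | alkenylmagnesium chloride from F3 | Cl[Mg]/C=C1\C[C@@H](C)[C@H](C)[C@@H](OC(=O)c2ccccc2)c2cc(OC)c(OC)c(OC)c12
F5 | step 8 | 4-hydroxy analogue of 16 (tertiary alcohol, epimer mixture at the carbinol carbon) | COC1=C(OC)C(O)(/C=C2\C[C@@H](C)[C@H](C)[C@@H](OC(=O)c3ccccc3)c3cc(OC)c(OC)c(OC)c23)C1=O
F6 | step 9 | 6',9-diol from global reduction of 18 | COC1=CC2(C[C@@H](C)[C@H](C)[C@@H](O)c3cc(OC)c(OC)c(OC)c23)C(O)C(OC)=C1OC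
F7 | step 9 | (7R,8S,9R)-9-hydroxy-2,3,3',4,5'-pentamethoxy-7,8-dimethyl-6,7,8,9-tetrahydrospiro[benzo[7]annulene-5,1'-cyclohexa[2,5]dien]-4'-one | COC1=CC2(C=C(OC)C1=O)C[C@@H](C)[C@H](C)[C@@H](O)c1cc(OC)c(OC)c(OC)c12
F8 | step 7 | triethylsilyl ether of 10 | C#CC[C@@H](C)[C@H](C)[C@@H](O[Si](CC)(CC)CC)c1cc(OC)c(OC)c(OC)c1Br
F9 | step 7 | lithium acetylide of F8 | [Li]C#CC[C@@H](C)[C@H](C)[C@@H](O[Si](CC)(CC)CC)c1cc(OC)c(OC)c(OC)c1Br
F10 | step 7 | lithium alkoxide from addition of F9 to 12 | COC1=C(OC)C(O[Li])(C#CC[C@@H](C)[C@H](C)[C@@H](O[Si](CC)(CC)CC)c2cc(OC)c(OC)c(OC)c2Br)C1=O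
F11 | step 7 | triethylsilyl ether analogue of 15 | COC1=C(OC)C(OC)(C#CC[C@@H](C)[C@H](C)[C@@H](O[Si](CC)(CC)CC)c2cc(OC)c(OC)c(OC)c2Br)C1=O
F12 | step 7 | free alcohol analogue of 15 | COC1=C(OC)C(OC)(C#CC[C@@H](C)[C@H](C)[C@@H](O)c2cc(OC)c(OC)c(OC)c2Br)C1=O
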